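**Plan**

1. Numbering: C1 = C(OH), C7 = its CH2OBz carbon, C2 = CHOBz, C3=C4, C5 and C6 = CHOAc. The retrosynthesis cuts the four ester C–O bonds, then C2–H (back to a C2 ketone conjugated with C3=C4), then C1–C7 (aldol with formaldehyde), then C1–O (enolate oxidation).
2. This leaves the 4,5-trans-dioxygenated cyclohex-2-enone from (−)-quinic acid, mapped with a shift of one ring atom (quinic C1→C2, C2→C3, C3→C4, C4→C5, C5→C6, C6→C1). The acid's own carboxyl carbon is excised and a new C7 is attached to the neighbouring ring carbon.
3. Enabling feature: C1 lies between C2, which can act as an enone carbonyl (C2=O/C3=C4), and C6, whose oxygen is trans to O5. Bridging O5/O6 in a trans-fused butane-2,3-diacetal (BDA) 1,4-dioxane ring locks the half-chair, so a C1 enolate keeps its β-oxygen and has one stereoelectronically preferred face.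
4. Forward order: the carbocycle is bought. Then BDA ring on, old carboxyl carbon off, C3=C4 by elimination, O onto C1, C7 onto C1 (key), C2 ketone reduced, two benzoates, BDA and MOM off, two acetates.
5. Stereochemistry: C5 and C6 are quinic acid C4 and C5. C1 is set in the key step by the locked ring. C2 is relayed from the new C7–OH by intramolecular hydride delivery.

Key step: step 7

Remark: the carbinol centre made at C1 in step 5 is planarised again in step 7. Compounds 8 and 9 are therefore drawn as the epimer expected from axial attack (O1 cis to O6), and either epimer serves.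

**Route**

Step 1
Reactants: 1 (−)-quinic acid
Product: 2 BDA methyl quinate
Conditions: butane-2,3-dione, HC(OMe)3, CSA (cat.), MeOH, reflux
Reagents that add atoms: butane-2,3-dione CC(=O)C(C)=O; methanol CO
Why: Fischer esterification and butane-2,3-diacetal formation run together under acid catalysis; the bis-acetal picks the only trans-diequatorial vicinal diol (quinic O4/O5 = target O5/O6), and its two new acetal centres settle as (S,S) under thermodynamic control with both OMe groups axial (double anomeric effect).

Step 2
Reactants: 2 BDA methyl quinate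
Product: 3 BDA triol
Conditions: NaBH4, MeOH, 0 °C to rt
Reagents that add atoms: none
Why: Borohydride reduction of an α-hydroxy ester, activated by the neighbouring hydroxyl, should give the 1,2-diol without touching the acetal or any stereocentre.

Step 3
Reactants: 3 BDA triol
Product: 4 BDA β-hydroxy ketone
Conditions: NaIO4, SiO2/H2O, CH2Cl2, rt
Reagents that add atoms: none
Why: Malaprade glycol cleavage acts on the only free vicinal diol, expels the former carboxyl carbon as formaldehyde and turns quinic C1 into the ketone that becomes C2.

Step 4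
Reactants: 4 BDA β-hydroxy ketone
Product: 6 BDA enone, via mesylate 5 (not isolated)
Conditions: MsCl, Et3N, CH2Cl2, 0 °C to rt
Reagents that add atoms: methanesulfonyl chloride CS(=O)(=O)Cl (its atoms remain only in 5)
Why: Mesylation of the axial β-hydroxyl followed by E1cB elimination installs C3=C4 in conjugation with the C2 carbonyl and leaves the C5 and C6 stereocentres untouched.

Step 5
Reactants: 6 BDA enone
Product: 8 α′-ketol, via sodium dienolate 7 (not isolated)
Conditions: NaHMDS, THF, −78 °C; 2-(phenylsulfonyl)-3-phenyloxaziridine, −78 °C; AcOH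
Reagents that add atoms: 2-(phenylsulfonyl)-3-phenyloxaziridine O=S(=O)(N1OC1c1ccccc1)c1ccccc1 (oxygen atom); sodium hexamethyldisilazide C[Si](C)(C)[N-][Si](C)(C)C.[Na+] (sodium only in 7)
Why: Davis oxidation of the kinetic cross-conjugated dienolate places oxygen on C1 (α′-hydroxylation of an enone), with the dioxane ring keeping the β C6–O bond out of alignment for E1cB loss; the new carbinol centre, expected from axial attack, needs no control because step 7 erases it.

Step 6
Reactants: 8 α′-ketol
Product: 9 MOM ether
Conditions: MOMCl, iPr2NEt, CH2Cl2, 0 °C to rt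
Reagents that add atoms: chloromethyl methyl ether COCCl
Why: Standard MOM protection masks the ketol hydroxyl so that step 7 needs one equivalent of base, no enediolate forms, and O1 cannot later compete with C7–OH as a directing group; no stereocentre is touched.

Step 7
Reactants: 9 MOM ether; 10 formaldehyde
Product: 12 aldol (C1-hydroxymethyl enone), via lithium dienolate 11 (not isolated)
Conditions: LDA, THF, −78 °C; HCHO (monomer in THF, from cracked paraformaldehyde), −78 °C; AcOH, −78 °C
Reagents that add atoms: formaldehyde (compound 10) C=O; lithium diisopropylamide CC(C)[N-]C(C)C.[Li+] (lithium only in 11)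
Why: LDA, guided by lithium coordination to the carbonyl and MOM oxygens, removes the C1–H kinetically to give the cross-conjugated 1-alkoxy dienolate 11, whose only nucleophilic carbon, C1, adds to monomeric formaldehyde; this is a crossed aldol (enolate hydroxymethylation), and the closest known type is the α′-alkylation and α′-hydroxymethylation of kinetic cyclohexenone enolates. No ring is closed. The one new stereocentre, the quaternary C1, is controlled by the trans-fused BDA dioxane: it freezes the half-chair with C6–H pseudo-axial, and the new bond forms anti to that C–H (axial, chair-like attack, staggered about C1–C6), which puts C7 cis to O6 while the OMOM group swings into the equatorial site away from the C6–O bond. The step needs α′- rather than γ-deprotonation (secured by the kinetic base at −78 °C) and retention of the β-oxygen O6 (secured because the dioxane holds the C6–O bond close to the nodal plane of the enolate π system, so E1cB loss and aromatisation find no overlap). Double addition is impossible because C1 becomes quaternary, and the acetic acid quench at −78 °C forestalls retro-aldol and intramolecular oxa-Michael addition, the latter also being opposed by the trans ring fusion. The free C7–OH created here is the handle that sets C2 in step 8.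

Step 8
Reactants: 12 aldol
Product: 14 C2,C7-diol, via alkoxydiacetoxyborohydride 13 (not isolated)
Conditions: Me4NBH(OAc)3, MeCN/AcOH (1:1), −30 to 0 °C; aq. Rochelle salt
Reagents that add atoms: tetramethylammonium triacetoxyborohydride C[N+](C)(C)C.CC(=O)O[BH-](OC(C)=O)OC(C)=O (hydride to 14; boron, acetate and cation only in 13)
Why: Evans–Saksena hydroxyl-directed reduction: exchange of one acetate for C7–OH gives 13, which passes hydride through a six-membered chair-like transition state to the carbonyl face that carries the axial C7, so C2–OH should end trans to C7 and cis to O1, while free triacetoxyborohydride is too weak to reduce the enone unaided and 1,4-delivery is out of reach.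

Step 9
Reactants: 14 C2,C7-diol
Product: 15 dibenzoate
Conditions: BzCl, pyridine, DMAP (cat.), CH2Cl2, 0 °C to rt
Reagents that add atoms: benzoyl chloride O=C(Cl)c1ccccc1
Why: DMAP-catalysed acylation esterifies the primary C7–OH and the secondary allylic C2–OH in one operation, all other oxygens being masked.

Step 10
Reactants: 15 dibenzoate
Product: 16 C1,C5,C6-triol
Conditions: TFA/H2O (9:1), CH2Cl2, 0 °C to rt
Reagents that add atoms: none
Why: Aqueous acid hydrolysis cleaves the bis-acetal and the formaldehyde acetal through oxocarbenium ions but not the benzoates, and no C–O bond at a stereocentre is broken.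

Step 11
Reactants: 16 C1,C5,C6-triol
Product: 17 target
Conditions: Ac2O, pyridine, rt
Reagents that add atoms: acetic anhydride CC(=O)OC(C)=O
Why: Acetylation without DMAP should stop at the two secondary hydroxyls, because the tertiary C1–OH flanked by three substituted carbons is too hindered, and this gives the target.

**Compound list**

1 | (−)-quinic acid, (1S,3R,4S,5R)-1,3,4,5-tetrahydroxycyclohexane-1-carboxylic acid | OC(=O)[C@]1(O)C[C@@H](O)[C@@H](O)[C@H](O)C1 | starting material
2 | BDA methyl quinate: methyl quinate with O4/O5 bridged by a (2S,3S)-2,3-dimethoxybutane-2,3-diyl unit (trans-fused 1,4-dioxane, both OMe axial); 1-OH and 3-OH free | COC(=O)[C@]1(O)C[C@@H](O)[C@H]2O[C@](C)(OC)[C@](OC)(C)O[C@@H]2C1 | intermediate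
3 | BDA triol: as 2 with CH2OH in place of CO2Me | OC[C@]1(O)C[C@@H](O)[C@H]2O[C@](C)(OC)[C@](OC)(C)O[C@@H]2C1 | intermediate
4 | BDA β-hydroxy ketone: 3-hydroxy-4,5-(BDA-dioxy)cyclohexanone, 3-OH axial and cis to O4 | O=C1C[C@@H](O)[C@H]2O[C@](C)(OC)[C@](OC)(C)O[C@@H]2C1 | intermediate
5 | mesylate of 4 | O=C1C[C@@H](OS(C)(=O)=O)[C@H]2O[C@](C)(OC)[C@](OC)(C)O[C@@H]2C1 | intermediate
6 | BDA enone, (2S,3S,4aR,8aR)-2,3-dimethoxy-2,3-dimethyl-2,3,4a,8a-tetrahydro-1,4-benzodioxin-6(5H)-one [(4R,5R)-4,5-trans-dioxygenated cyclohex-2-enone] | O=C1C=C[C@H]2O[C@](C)(OC)[C@](OC)(C)O[C@@H]2C1 | intermediate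
7 | sodium dienolate of 6 (C1=C2–O−, C3=C4) | [Na+].[O-]C=1C=C[C@H]2O[C@](C)(OC)[C@](OC)(C)O[C@@H]2C=1 | intermediate
8 | α′-ketol: 6 with OH on C1, drawn cis to O6 | O=C1C=C[C@H]2O[C@](C)(OC)[C@](OC)(C)O[C@@H]2[C@@H]1O | intermediate
9 | MOM ether of 8 | O=C1C=C[C@H]2O[C@](C)(OC)[C@](OC)(C)O[C@@H]2[C@@H]1OCOC | intermediate
10 | formaldehyde (monomer from commercial paraformaldehyde) | C=O | starting material
11 | lithium dienolate of 9 (C1(OMOM)=C2–O−, C3=C4) | [Li+].[O-]C=1C=C[C@H]2O[C@](C)(OC)[C@](OC)(C)O[C@@H]2C=1OCOC | intermediate
12 | aldol: enone with quaternary C1 bearing OMOM (equatorial, trans to O6) and CH2OH (axial, cis to O6) | O=C1C=C[C@H]2O[C@](C)(OC)[C@](OC)(C)O[C@@H]2[C@@]1(CO)OCOC | intermediate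
13 | tetramethylammonium alkoxydiacetoxyborohydride formed at O7 of 12 | C[N+](C)(C)C.O=C1C=C[C@H]2O[C@](C)(OC)[C@](OC)(C)O[C@@H]2[C@@]1(CO[BH-](OC(C)=O)OC(C)=O)OCOC | intermediate
14 | C2,C7-diol: C2–OH trans to C7 and cis to O1 | O[C@H]1C=C[C@H]2O[C@](C)(OC)[C@](OC)(C)O[C@@H]2[C@@]1(CO)OCOC | intermediate
15 | dibenzoate of 14 (O2 and O7) | O=C(c1ccccc1)O[C@H]2C=C[C@H]3O[C@](C)(OC)[C@](OC)(C)O[C@@H]3[C@@]2(COC(=O)c4ccccc4)OCOC | intermediate
16 | C1,C5,C6-triol 2,7-dibenzoate | O=C(c1ccccc1)O[C@H]2C=C[C@@H](O)[C@H](O)[C@@]2(COC(=O)c3ccccc3)O | intermediate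
17 | target (1S,2S,5R,6S in the numbering used here) | CC(=O)O[C@@H]1C=C[C@H](OC(=O)c2ccccc2)[C@@](O)(COC(=O)c2ccccc2)[C@H]1OC(C)=O | target

Total step count: 11. Longest linear sequence: 11 steps (from 1).

**Steps most likely to fail**

1. Step 7. The risk is attack of formaldehyde on the undesired face of the tetrasubstituted dienolate (poor facial selectivity).
   - The fallback reverses the order in which carbon and oxygen arrive at C1. The group that enters last takes the same ring face in either order, so the reversal gives the opposite C1 configuration.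
   - It sets out from 6 and comes back at 12.
   - Kinetic enolisation of 6 (LDA, THF, −78 °C) and trapping with formaldehyde gives the α′-hydroxymethyl enone F1.
   - TBSCl/imidazole gives the silyl ether F2.
   - NaHMDS and the Davis oxaziridine oxidise its dienolate to the tertiary ketol F3.
   - MOMCl, iPr2NEt and NaI in warm 1,2-dichloroethane give the MOM ether F4.
   - TBAF buffered with AcOH removes the silyl group and returns to 12.

2. Step 8. The risk is slow ligand exchange or hydride transfer at the hindered conjugated carbonyl, so that undirected reduction from the open face competes (poor facial selectivity).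
   - The fallback uses the open face on purpose and then inverts C2.
   - It sets out from 12 and comes back at 15.
   - One equivalent of BzCl in pyridine at 0 °C gives the primary benzoate F5.
   - Luche reduction (NaBH4, CeCl3·7H2O, MeOH, −78 °C), anti to the axial C7, gives the C2-epimeric allylic alcohol F6.
   - Mitsunobu reaction with benzoic acid (PPh3, DIAD, toluene) inverts C2 while installing the second benzoate, giving 15.

3. Step 10. The risk is that the tertiary MOM ether lags behind the BDA acetal, and prolonged acid then promotes benzoyl migration to the freed hydroxyls or ionisation of the allylic benzoate.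
   - The fallback unmasks in stages, with acetylation in between.
   - It sets out from 15 and comes back at 17.
   - Short exposure to TFA/H2O at 0 °C removes only the BDA unit and gives the diol F7.
   - Ac2O/pyridine gives the diacetate F8.
   - Me2BBr (CH2Cl2, −78 °C, then aq. NaHCO3) cleaves the MOM ether when no free secondary hydroxyl is left to accept an acyl group, giving 17.

**Further compounds**

F1 | step 7 | α′-hydroxymethyl enone (CH2OH on C1, drawn cis to O6) | O=C1C=C[C@H]2O[C@](C)(OC)[C@](OC)(C)O[C@@H]2[C@@H]1CO
F2 | step 7 | silyl ether (TBS ether of F1) | O=C1C=C[C@H]2O[C@](C)(OC)[C@](OC)(C)O[C@@H]2[C@@H]1CO[Si](C)(C)C(C)(C)C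
F3 | step 7 | tertiary ketol (C1–OH trans to O6, CH2OTBS cis to O6) | O=C1C=C[C@H]2O[C@](C)(OC)[C@](OC)(C)O[C@@H]2[C@@]1(CO[Si](C)(C)C(C)(C)C)O
F4 | step 7 | MOM ether of F3 | O=C1C=C[C@H]2O[C@](C)(OC)[C@](OC)(C)O[C@@H]2[C@@]1(CO[Si](C)(C)C(C)(C)C)OCOC
F5 | step 8 | primary benzoate of 12 | O=C1C=C[C@H]2O[C@](C)(OC)[C@](OC)(C)O[C@@H]2[C@@]1(COC(=O)c3ccccc3)OCOC
F6 | step 8 | C2-epimeric allylic alcohol (C2–OH cis to C7) | O[C@@H]1C=C[C@H]2O[C@](C)(OC)[C@](OC)(C)O[C@@H]2[C@@]1(COC(=O)c3ccccc3)OCOC
F7 | step 10 | diol (C5,C6-diol 2,7-dibenzoate with C1–OMOM) | O=C(c1ccccc1)O[C@H]2C=C[C@@H](O)[C@H](O)[C@@]2(COC(=O)c3ccccc3)OCOC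
F8 | step 10 | diacetate of F7 | O=C(c1ccccc1)O[C@H]2C=C[C@@H](OC(C)=O)[C@H](OC(C)=O)[C@@]2(COC(=O)c3ccccc3)OCOC
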